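## The problem

Podocarpusflavone A, compound 23, is an apigenin unit and an acacetin unit joined by one bond between C3' of the apigenin ring B and C8'' of the acacetin ring A (apigenin atoms carry no prime or one, acacetin atoms two or three). That bond has three ortho substituents (the 4'-oxygen, the 7''-oxygen and C8a'' with the ring oxygen O1''), so it is hindered to make. The molecule has no stereocentre and the axis is drawn without configuration, so nothing has to be controlled in space. Five of the six phenolic oxygens are free and only the 4'''-oxygen is methylated, so the methyl ether must survive a global deprotection. Ring A of the acacetin unit is a phloroglucinol in which two oxygens, on C5'' and C8a'', flank C4a''. The pyranone must close onto the one next to C8'', because closure onto the other gives the 6''-linked isomer, and 5-hydroxyflavones can drift between the two under strong acid (Wessely–Moser rearrangement). The sensitive elements are the two pyranones (opened by hydroxide and hard nucleophiles, C2=C3 reducible), the electron-rich carbons C6, C8 and C6'' (open to stray halogenation or C-alkylation) and any free 1,3-diketone on a 2,6-dioxygenated aryl ring (retro-Claisen cleavage). The feature that invites the key step is the chain C2''–C3''–C4'': three carbons with oxygen at both ends, held between C4a'' and the anisyl ring, which is the oxidation pattern stored in a 3,5-diarylisoxazole that an alkyne on C4a'' and the nitrile oxide of 4-methoxybenzaldehyde can assemble.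

## Retrosynthesis

**23 from 22.** The last cut removes five O–benzyl bonds from pentabenzyl ether 22. Benzyl is chosen because it survives the acid that closes ring C of the acacetin unit and can then be cleaved by a boron Lewis acid that leaves a non-chelated aryl methyl ether alone. The debenzylation has to come last, because the C5'' oxygen must stay blocked until the pyranone exists.

**22 from 20.** The O1''–C2'' bond is cut, leading to the Z-enaminone 20, in which C4'' is already a ketone and C2'' carries an amino group as a leaving group. The neighbouring options, a Baker–Venkataraman diketone or oxidation of a chalcone, would need strong base or a free diketone next to the finished apigenin pyranone. The enaminone needs only acid. In 20 the C8a'' oxygen is an acetal (methoxymethyl) and the C5'' oxygen a benzyl ether, so acid frees only the oxygen that must become O1''. Free phenol 21 forms in the flask and closes with loss of ammonia.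

**20 from 19.** The N–O bond is re-formed, giving the 3,5-diarylisoxazole 19. The forward reaction must be a reduction that cleaves N–O and spares benzyl ethers. Hydrogenolysis is excluded, because a free C5'' hydroxyl would compete in the ring closure.

**19 from 14 and 18.** This is the key disconnection. Cutting C2''–C3'' and C4''–O of the isoxazole gives the terminal alkyne 14 on C4a'' and 4-methoxybenzonitrile oxide 18, made in the flask from hydroximoyl chloride 17. The anisyl ring and its methyl ether arrive in one small fragment at a late stage. No diketone is ever free, and the conditions are close to neutral. The reaction must be regioselective (oxygen to the substituted alkyne carbon) and must leave the apigenin C2=C3 bond alone.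

**14 from 13.** The C3''–C4'' bond is cut, a one-carbon homologation of aldehyde 13. The formyl group comes with the starting material and needs no second halogen on ring A, which a Sonogashira route to the same alkyne would require.

**13 from 4 and 12.** The biaryl bond C3'–C8'' is cut between aryl iodide 4 and flavone boronate 12. Boron sits on ring B, which has one ortho substituent and is less prone to protodeboronation than a 2,6-dioxygenated ring. The iodide sits on the hindered, electron-rich ring A, where the better leaving group is needed. The coupling is placed before the alkyne is made, because a terminal alkyne and an aryl iodide do not coexist under palladium catalysis. It is placed after the apigenin pyranone is complete, so that the two halves are built in parallel.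

**4 from 1.** Iodide 4 goes back through iodophenol 3 and dibenzyl ether 2 to 2,4,6-trihydroxybenzaldehyde 1. The hydroxyl that stays free in 2, chelated to the formyl group, directs iodine to its ortho position (the future C8'') and then receives the methoxymethyl group. One hydrogen bond thus fixes both the position of the biaryl bond and the oxygen that will close ring C.

**12 from 5 and 7.** Boronate 12 comes from bromoflavone 11 by borylation. 11 comes from chalcone 9 by oxidative cyclization through flavanone 10. 9 comes from acetophenone 6 and aldehyde 8, which are the benzyl ethers of 2,4,6-trihydroxyacetophenone 5 and 3-bromo-4-hydroxybenzaldehyde 7.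

**17 from 15.** Hydroximoyl chloride 17 comes from oxime 16 and this from 4-methoxybenzaldehyde 15. 17 is isolated so that no electrophilic chlorine meets the electron-rich rings of 14.

## Roads not taken

**Alternative 1:** The cut runs through ring A of the acacetin unit, at C8''–C8a'' and C6''–C7''. In the forward step 3-ethoxycyclobut-2-en-1-one A1 is heated with the aryl triisopropylsilyloxyalkyne A2, whose aryl group is ring B with a dioxolane-masked formyl group. Ring opening to a vinylketene, [2+2] addition to the ynol ether, a second ring opening and a six-electron closure (Danheiser benzannulation) would give phenol A3.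
- Merits: the hindered biaryl bond is made without cross-coupling, and the three ring A oxygens arrive differentiated, with only the C8a'' oxygen free. On both points this road is better than the chosen plan.
- Weak points: A1 and A2 are not catalogue compounds, and A2 needs strong-base ynolate chemistry next to an ortho substituent. A3 still lacks C4'', so ring A must be acylated at C4a'' in competition with C6''. Both pyranones and the whole apigenin ring A remain to be built in a linear sequence. The C5'' ethyl ether later has to be cleaved beside the 4''' methyl ether.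
- Comparison: the chosen plan sets convergence against this, with two halves from cheap phloroglucinol derivatives and a coupling whose steric pattern is the known one of 8-iodoflavones with flavone 3'-boronates.

**Alternative 2:** The cut is in ring A of the apigenin unit, between C4a and the carbon that becomes C8a. In the forward step a magnesium alkoxide opens the 4-hydroxy-2-pyrone A4 to a triketo ester, which closes by Claisen condensation to the 2',4',6'-trihydroxychalcone A5 carrying the protected acacetin unit.
- Merits: the step mirrors the biosynthesis. Because the new phloroglucinol ring is symmetric, the later pyranone closure has no regiochemical question and the apigenin ring A needs no protecting groups. In protecting-group economy on that ring it is better than the chosen plan.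
- Weak points: it builds the one ring that is bought intact as compound 5. A4 must be made by acylating a pyrone dianion with a cinnamate that already carries a base-sensitive flavone and a Michael-acceptor enone. The triketo ester can close in the aldol mode as well as the Claisen mode. Oxidizing the free trihydroxychalcone A5 to the flavone is less clean than the same step on 9. The two hard problems, the biaryl bond and the direction of closure of the acacetin pyranone, are left untouched upstream.
- Comparison: the chosen plan solves those two problems directly and is shorter.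

**Alternative 3:** The cut is in ring B, at C2'–C3' and C1'–C6', with the C3'–C8'' bond already present as a benzylic bond of the diene. In the forward step the 1-methoxy-3-trimethylsilyloxy-4-arylbutadiene A6, whose aryl group is C8'' of dibenzylacacetin, adds to the dienophile methyl propiolate A7 and loses methanol to give the hydroxybenzoate A8.
- Merits: no hindered cross-coupling. The polarization of diene A6 and dienophile A7 fixes the substitution pattern of ring B. The 4'-hydroxyl and a carboxyl handle arrive in one step.
- Weak points: A6 has to be made by silylating the methoxy enone A9, whose four-carbon chain sits on C8'' of dibenzylacacetin, and putting that chain on C8'' meets the same 6-versus-8 problem as the biaryl bond. The silylation of A9 must give the right enol ether geometry in the presence of the pyranone. The reacting diene terminus carries a di-ortho-substituted aryl group, which slows the cycloaddition with a singly activated alkyne such as A7. After A8 the whole apigenin unit must still be built from the ester under basic conditions next to a finished flavone.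
- Comparison: in avoiding the cross-coupling it is equal to the chosen plan or better. The chosen plan sets against it a shorter, convergent sequence in which every base-mediated step is finished before either pyranone has to survive it, apart from one homologation in mild carbonate.

Key step: step 13

Assumption: the C3'–C8'' axis is taken as configurationally undefined, as drawn, so no atroposelective step is planned.

## Route

Step 1
Reactants: 1 2,4,6-trihydroxybenzaldehyde
Product: 2 4,6-bis(benzyloxy)-2-hydroxybenzaldehyde
Conditions: BnBr (2.1 equiv), K2CO3, DMF, 0 °C to rt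
Reagents that add atoms: benzyl bromide, BrCc1ccccc1
Why: Williamson etherification; the hydroxyl para to the formyl group and one ortho hydroxyl are alkylated, while the remaining ortho hydroxyl is locked in a hydrogen bond to the carbonyl and is the least nucleophilic, a selectivity well known for 2,4,6-trihydroxyaryl carbonyl compounds.

Step 2
Reactants: 2 4,6-bis(benzyloxy)-2-hydroxybenzaldehyde
Product: 3 4,6-bis(benzyloxy)-2-hydroxy-3-iodobenzaldehyde
Conditions: NIS (1.05 equiv), TFA (cat.), MeCN, 0 °C to rt
Reagents that add atoms: N-iodosuccinimide, O=C1CCC(=O)N1I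
Why: Electrophilic aromatic iodination; C3 is ortho to the free phenol, para to a benzyloxy group and less crowded than C5 between two benzyloxy groups, and halogenation of 2-hydroxy-4,6-dialkoxyaryl carbonyl compounds is known to go ortho to the free hydroxyl. This puts iodine on the carbon that becomes C8''.

Step 3
Reactants: 3 4,6-bis(benzyloxy)-2-hydroxy-3-iodobenzaldehyde
Product: 4 4,6-bis(benzyloxy)-3-iodo-2-(methoxymethoxy)benzaldehyde
Conditions: NaH, MOMCl, DMF, 0 °C
Reagents that add atoms: chloromethyl methyl ether, COCCl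
Why: O-alkylation of the sodium phenoxide; deprotonation breaks the chelate, the aldehyde has no enolizable hydrogen, and the acetal marks the future O1'' as the only acid-labile oxygen on ring A.

Step 4
Reactants: 5 2,4,6-trihydroxyacetophenone
Product: 6 1-[2,4-bis(benzyloxy)-6-hydroxyphenyl]ethanone
Conditions: BnBr (2.1 equiv), K2CO3, DMF, rt
Reagents that add atoms: benzyl bromide, BrCc1ccccc1
Why: Williamson etherification with the same chelation-based selectivity as in step 1; the free ortho hydroxyl is the one needed for the later pyranone closure.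

Step 5
Reactants: 7 3-bromo-4-hydroxybenzaldehyde
Product: 8 4-(benzyloxy)-3-bromobenzaldehyde
Conditions: BnBr, K2CO3, DMF, rt
Reagents that add atoms: benzyl bromide, BrCc1ccccc1
Why: Williamson etherification of an acidic, unhindered phenol.

Step 6
Reactants: 6 1-[2,4-bis(benzyloxy)-6-hydroxyphenyl]ethanone; 8 4-(benzyloxy)-3-bromobenzaldehyde
Product: 9 (E)-1-[2,4-bis(benzyloxy)-6-hydroxyphenyl]-3-[4-(benzyloxy)-3-bromophenyl]prop-2-en-1-one
Conditions: KOH (aq.), EtOH/THF, rt
Reagents that add atoms: none
Why: Claisen–Schmidt condensation; the aldehyde cannot enolize, and E1cB loss of water from the aldol gives the E-enone, the standard entry to 2'-hydroxychalcones.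

Step 7
Reactants: 9 (E)-1-[2,4-bis(benzyloxy)-6-hydroxyphenyl]-3-[4-(benzyloxy)-3-bromophenyl]prop-2-en-1-one
Product: 11 5,7-bis(benzyloxy)-2-[4-(benzyloxy)-3-bromophenyl]-4H-chromen-4-one, via racemic flavanone 10 (not isolated)
Conditions: I2 (10 mol%), DMSO, 130 °C
Reagents that add atoms: none
Why: Iodine-catalysed oxidative cyclization of a 2'-hydroxychalcone: oxa-Michael closure to flavanone 10, alpha-iodination and loss of HI; DMSO reoxidizes HI, so iodine stays catalytic and the benzyl ethers see no stoichiometric acid. The stereocentre of 10 is racemic and is destroyed in the same flask.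

Step 8
Reactants: 11 5,7-bis(benzyloxy)-2-[4-(benzyloxy)-3-bromophenyl]-4H-chromen-4-one
Product: 12 5,7-bis(benzyloxy)-2-[4-(benzyloxy)-3-(4,4,5,5-tetramethyl-1,3,2-dioxaborolan-2-yl)phenyl]-4H-chromen-4-one
Conditions: B2pin2, PdCl2(dppf) (5 mol%), KOAc, 1,4-dioxane, 90 °C
Reagents that add atoms: bis(pinacolato)diboron, CC1(C)OB(OC1(C)C)B1OC(C)(C)C(C)(C)O1
Why: Miyaura borylation of an aryl bromide; the weak acetate base leaves the pyranone and the benzyl ethers untouched, and 3'-haloflavones are established substrates.

Step 9
Reactants: 4 4,6-bis(benzyloxy)-3-iodo-2-(methoxymethoxy)benzaldehyde; 12 5,7-bis(benzyloxy)-2-[4-(benzyloxy)-3-(4,4,5,5-tetramethyl-1,3,2-dioxaborolan-2-yl)phenyl]-4H-chromen-4-one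
Product: 13 4,6-bis(benzyloxy)-3-{2-(benzyloxy)-5-[5,7-bis(benzyloxy)-4-oxo-4H-chromen-2-yl]phenyl}-2-(methoxymethoxy)benzaldehyde
Conditions: Pd(OAc)2 (5 mol%), SPhos (10 mol%), K3PO4, toluene/H2O, 90 °C
Reagents that add atoms: none
Why: Suzuki–Miyaura coupling to a tri-ortho-substituted biaryl; a bulky dialkylbiarylphosphine drives oxidative addition into the hindered, electron-rich iodide and the reductive elimination. The steric pattern matches the known couplings of 8-iodoflavones with flavone 3'-boronates.

Step 10
Reactants: 13 4,6-bis(benzyloxy)-3-{2-(benzyloxy)-5-[5,7-bis(benzyloxy)-4-oxo-4H-chromen-2-yl]phenyl}-2-(methoxymethoxy)benzaldehyde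
Product: 14 5,7-bis(benzyloxy)-2-{4-(benzyloxy)-3-[4,6-bis(benzyloxy)-3-ethynyl-2-(methoxymethoxy)phenyl]phenyl}-4H-chromen-4-one
Conditions: dimethyl (1-diazo-2-oxopropyl)phosphonate, K2CO3, MeOH/THF, 0 °C to rt
Reagents that add atoms: dimethyl (1-diazo-2-oxopropyl)phosphonate (Ohira–Bestmann reagent), CC(=O)C(=[N+]=[N-])P(=O)(OC)OC
Why: Ohira–Bestmann homologation; methanolysis frees the diazomethylphosphonate anion, which olefinates the aldehyde, and loss of N2 with a 1,2-hydrogen shift gives the alkyne. Carbonate in methanol at room temperature spares the pyranone, the acetal and the benzyl ethers, and 2,4,6-trialkoxybenzaldehydes are known substrates.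

Step 11
Reactants: 15 4-methoxybenzaldehyde
Product: 16 (E)-4-methoxybenzaldehyde oxime
Conditions: NH2OH·HCl, NaOAc, EtOH/H2O, rt
Reagents that add atoms: hydroxylamine hydrochloride, Cl.NO
Why: Condensation of an aldehyde with hydroxylamine; the aryl aldoxime forms as the E isomer.

Step 12
Reactants: 16 (E)-4-methoxybenzaldehyde oxime
Product: 17 (Z)-N-hydroxy-4-methoxybenzimidoyl chloride
Conditions: NCS, DMF, rt
Reagents that add atoms: N-chlorosuccinimide, O=C1CCC(=O)N1Cl
Why: Chlorination of an aldoxime at carbon with NCS in DMF, the standard route to hydroximoyl chlorides; isolating 17 keeps electrophilic chlorine away from the electron-rich rings of 14.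

Step 13
Reactants: 14 5,7-bis(benzyloxy)-2-{4-(benzyloxy)-3-[4,6-bis(benzyloxy)-3-ethynyl-2-(methoxymethoxy)phenyl]phenyl}-4H-chromen-4-one; 17 (Z)-N-hydroxy-4-methoxybenzimidoyl chloride
Product: 19 5,7-bis(benzyloxy)-2-{4-(benzyloxy)-3-[4,6-bis(benzyloxy)-2-(methoxymethoxy)-3-[3-(4-methoxyphenyl)isoxazol-5-yl]phenyl]phenyl}-4H-chromen-4-one, via 4-methoxybenzonitrile oxide 18 (not isolated)
Conditions: 17 (3 equiv), Et3N (slow addition), toluene, 60 °C
Reagents that add atoms: none
Why: Triethylamine removes HCl from 17 to give nitrile oxide 18, which adds across the terminal alkyne of 14 in a concerted, asynchronous [3+2] (Huisgen) cycloaddition. The closest known reaction type is the addition of aryl nitrile oxides to terminal arylalkynes to give 3,5-diarylisoxazoles. The five-membered ring closes in one intermolecular event in which the C2''–C3'' and C4''–O bonds form in the same transition state, and no stereocentre is created. The step needs regioselectivity: the nitrile oxide carbon with its anisyl group bonds to the unsubstituted alkyne terminus and oxygen to the substituted carbon, as both sterics and the polarization of an arylalkyne dictate, so oxygen lands on C4''. It needs chemoselectivity against the apigenin C2=C3 bond, which is trisubstituted and part of a vinylogous ester and so a poor dipolarophile. It must outrun dimerization of 18 to the furoxan, which slow addition of base and an excess of 17 keep in check. The two ortho substituents of ring A twist the ring but leave the linear alkyne terminus open.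

Step 14
Reactants: 19 5,7-bis(benzyloxy)-2-{4-(benzyloxy)-3-[4,6-bis(benzyloxy)-2-(methoxymethoxy)-3-[3-(4-methoxyphenyl)isoxazol-5-yl]phenyl]phenyl}-4H-chromen-4-one
Product: 20 (Z)-3-amino-1-{4,6-bis(benzyloxy)-3-[2-(benzyloxy)-5-(5,7-bis(benzyloxy)-4-oxo-4H-chromen-2-yl)phenyl]-2-(methoxymethoxy)phenyl}-3-(4-methoxyphenyl)prop-2-en-1-one
Conditions: Mo(CO)6, MeCN/THF/H2O, 80 °C
Reagents that add atoms: none
Why: Reductive N–O cleavage of an isoxazole by Mo(CO)6 in wet acetonitrile (coordination at nitrogen, insertion into the weak N–O bond, protonation by water) gives the Z-enaminone held by an N–H···O=C hydrogen bond. The conditions are neutral and not hydrogenolytic, so the benzyl ethers, the acetal and both C2=C3 bonds remain.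

Step 15
Reactants: 20 (Z)-3-amino-1-{4,6-bis(benzyloxy)-3-[2-(benzyloxy)-5-(5,7-bis(benzyloxy)-4-oxo-4H-chromen-2-yl)phenyl]-2-(methoxymethoxy)phenyl}-3-(4-methoxyphenyl)prop-2-en-1-one
Product: 22 5,7-bis(benzyloxy)-8-{2-(benzyloxy)-5-[5,7-bis(benzyloxy)-4-oxo-4H-chromen-2-yl]phenyl}-2-(4-methoxyphenyl)-4H-chromen-4-one, via free phenol enaminone 21 (not isolated)
Conditions: HCl (aq.), MeOH/THF, 55 °C
Reagents that add atoms: none
Why: Acid-catalysed acetal exchange with methanol frees phenol 21, which adds 6-endo-trig to C2'' of the protonated enaminone and expels ammonia, a known flavone synthesis from 2-hydroxyaryl enaminones. Because the C5'' oxygen is still benzylated, only the C8a'' oxygen can close, so the 8''-linked pyranone alone can form.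

Step 16
Reactants: 22 5,7-bis(benzyloxy)-8-{2-(benzyloxy)-5-[5,7-bis(benzyloxy)-4-oxo-4H-chromen-2-yl]phenyl}-2-(4-methoxyphenyl)-4H-chromen-4-one
Product: 23 podocarpusflavone A, 8-[5-(5,7-dihydroxy-4-oxo-4H-chromen-2-yl)-2-hydroxyphenyl]-5,7-dihydroxy-2-(4-methoxyphenyl)-4H-chromen-4-one
Conditions: BCl3, pentamethylbenzene, CH2Cl2, −78 to 0 °C; MeOH/H2O quench
Reagents that add atoms: none
Why: Lewis acid cleavage of aryl benzyl ethers by BCl3 with pentamethylbenzene as a non-basic trap for the benzyl cation, which protects the phloroglucinol carbons from C-benzylation. The 4''' methyl ether has no chelating neighbour and should survive at low temperature.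

## Compound list

1 | 2,4,6-trihydroxybenzaldehyde | O=Cc1c(O)cc(O)cc1O | starting material
2 | 4,6-bis(benzyloxy)-2-hydroxybenzaldehyde | O=Cc1c(O)cc(OCc2ccccc2)cc1OCc1ccccc1 | intermediate
3 | 4,6-bis(benzyloxy)-2-hydroxy-3-iodobenzaldehyde | O=Cc1c(O)c(I)c(OCc2ccccc2)cc1OCc1ccccc1 | intermediate
4 | 4,6-bis(benzyloxy)-3-iodo-2-(methoxymethoxy)benzaldehyde | COCOc1c(I)c(OCc2ccccc2)cc(OCc2ccccc2)c1C=O | intermediate
5 | 2,4,6-trihydroxyacetophenone | CC(=O)c1c(O)cc(O)cc1O | starting material
6 | 1-[2,4-bis(benzyloxy)-6-hydroxyphenyl]ethanone | CC(=O)c1c(O)cc(OCc2ccccc2)cc1OCc1ccccc1 | intermediate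
7 | 3-bromo-4-hydroxybenzaldehyde | O=Cc1ccc(O)c(Br)c1 | starting material
8 | 4-(benzyloxy)-3-bromobenzaldehyde | O=Cc1ccc(OCc2ccccc2)c(Br)c1 | intermediate
9 | (E)-1-[2,4-bis(benzyloxy)-6-hydroxyphenyl]-3-[4-(benzyloxy)-3-bromophenyl]prop-2-en-1-one | O=C(/C=C/c1ccc(OCc2ccccc2)c(Br)c1)c1c(O)cc(OCc2ccccc2)cc1OCc1ccccc1 | intermediate
10 | racemic 5,7-bis(benzyloxy)-2-[4-(benzyloxy)-3-bromophenyl]chroman-4-one (not isolated) | O=C1CC(c2ccc(OCc3ccccc3)c(Br)c2)Oc2cc(OCc3ccccc3)cc(OCc3ccccc3)c21 | intermediate
11 | 5,7-bis(benzyloxy)-2-[4-(benzyloxy)-3-bromophenyl]-4H-chromen-4-one | O=c1cc(-c2ccc(OCc3ccccc3)c(Br)c2)oc2cc(OCc3ccccc3)cc(OCc3ccccc3)c12 | intermediate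
12 | 5,7-bis(benzyloxy)-2-[4-(benzyloxy)-3-(4,4,5,5-tetramethyl-1,3,2-dioxaborolan-2-yl)phenyl]-4H-chromen-4-one | O=c1cc(-c2ccc(OCc3ccccc3)c(B3OC(C)(C)C(C)(C)O3)c2)oc2cc(OCc3ccccc3)cc(OCc3ccccc3)c12 | intermediate
13 | 4,6-bis(benzyloxy)-3-{2-(benzyloxy)-5-[5,7-bis(benzyloxy)-4-oxo-4H-chromen-2-yl]phenyl}-2-(methoxymethoxy)benzaldehyde | COCOc1c(C=O)c(OCc2ccccc2)cc(OCc2ccccc2)c1-c1cc(-c2cc(=O)c3c(OCc4ccccc4)cc(OCc4ccccc4)cc3o2)ccc1OCc1ccccc1 | intermediate
14 | 5,7-bis(benzyloxy)-2-{4-(benzyloxy)-3-[4,6-bis(benzyloxy)-3-ethynyl-2-(methoxymethoxy)phenyl]phenyl}-4H-chromen-4-one | COCOc1c(C#C)c(OCc2ccccc2)cc(OCc2ccccc2)c1-c1cc(-c2cc(=O)c3c(OCc4ccccc4)cc(OCc4ccccc4)cc3o2)ccc1OCc1ccccc1 | intermediate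
15 | 4-methoxybenzaldehyde | COc1ccc(C=O)cc1 | starting material
16 | (E)-4-methoxybenzaldehyde oxime | COc1ccc(/C=N/O)cc1 | intermediate
17 | (Z)-N-hydroxy-4-methoxybenzimidoyl chloride | COc1ccc(/C(Cl)=N/O)cc1 | intermediate
18 | 4-methoxybenzonitrile oxide (not isolated) | COc1ccc(C#[N+][O-])cc1 | intermediate
19 | 5,7-bis(benzyloxy)-2-{4-(benzyloxy)-3-[4,6-bis(benzyloxy)-2-(methoxymethoxy)-3-[3-(4-methoxyphenyl)isoxazol-5-yl]phenyl]phenyl}-4H-chromen-4-one | COCOc1c(-c2cc(-c3ccc(OC)cc3)no2)c(OCc2ccccc2)cc(OCc2ccccc2)c1-c1cc(-c2cc(=O)c3c(OCc4ccccc4)cc(OCc4ccccc4)cc3o2)ccc1OCc1ccccc1 | intermediate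
20 | (Z)-3-amino-1-{4,6-bis(benzyloxy)-3-[2-(benzyloxy)-5-(5,7-bis(benzyloxy)-4-oxo-4H-chromen-2-yl)phenyl]-2-(methoxymethoxy)phenyl}-3-(4-methoxyphenyl)prop-2-en-1-one | COCOc1c(C(=O)/C=C(\N)c2ccc(OC)cc2)c(OCc2ccccc2)cc(OCc2ccccc2)c1-c1cc(-c2cc(=O)c3c(OCc4ccccc4)cc(OCc4ccccc4)cc3o2)ccc1OCc1ccccc1 | intermediate
21 | (Z)-3-amino-1-{4,6-bis(benzyloxy)-3-[2-(benzyloxy)-5-(5,7-bis(benzyloxy)-4-oxo-4H-chromen-2-yl)phenyl]-2-hydroxyphenyl}-3-(4-methoxyphenyl)prop-2-en-1-one (not isolated) | Oc1c(C(=O)/C=C(\N)c2ccc(OC)cc2)c(OCc2ccccc2)cc(OCc2ccccc2)c1-c1cc(-c2cc(=O)c3c(OCc4ccccc4)cc(OCc4ccccc4)cc3o2)ccc1OCc1ccccc1 | intermediate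
22 | 5,7-bis(benzyloxy)-8-{2-(benzyloxy)-5-[5,7-bis(benzyloxy)-4-oxo-4H-chromen-2-yl]phenyl}-2-(4-methoxyphenyl)-4H-chromen-4-one | COc1ccc(-c2cc(=O)c3c(OCc4ccccc4)cc(OCc4ccccc4)c(-c4cc(-c5cc(=O)c6c(OCc7ccccc7)cc(OCc7ccccc7)cc6o5)ccc4OCc4ccccc4)c3o2)cc1 | intermediate
23 | podocarpusflavone A | COc1ccc(-c2cc(=O)c3c(O)cc(O)c(-c4cc(-c5cc(=O)c6c(O)cc(O)cc6o5)ccc4O)c3o2)cc1 | target

## Step count and risks

Total: 16 steps. Longest linear sequence: 10 steps (steps 4, 6, 7, 8, 9, 10, 13, 14, 15, 16, from compound 5 to compound 23).

**Step 13 (key step).** The likeliest failure is dimerization of nitrile oxide 18 to the furoxan outrunning its addition to the hindered, electron-rich alkyne, so that 14 is recovered. The fallback sets out from 14 and comes back at 22. Acyl Sonogashira coupling of 14 with 4-methoxybenzoyl chloride (PdCl2(PPh3)2, CuI, Et3N, THF) should give the ynone 3-aryl-1-(4-methoxyphenyl)prop-2-yn-1-one F1. Conjugate addition of pyrrolidine to F1 should give the E-enaminone F2, with nitrogen on C4''. Aqueous HCl in MeOH/THF then removes the methoxymethyl group of F2; the phenol closes onto the anisoyl carbonyl (C2''), water is lost, and the C4'' iminium is hydrolysed with release of pyrrolidine to give 22. This path uses a copper acetylide instead of a dipole and needs no nitrile oxide.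

**Step 9.** Slow oxidative addition and transmetalation at the doubly flanked iodide may let protodeboronation of the poorly soluble boronate 12 and reductive loss of iodine take over. The fallback sets out from 3, 8 and 6 and comes back at 13. Miyaura borylation of 8 should give the small boronate 4-(benzyloxy)-3-(pinacolboryl)benzaldehyde F3, which can be used in large excess. Suzuki coupling of F3 with iodophenol 3 should give the dialdehyde biaryl F4. Under KOH the salicylaldehyde formyl group of F4 is deactivated as its phenoxide, so Claisen–Schmidt condensation with 6 should take place at the ring B aldehyde and give chalcone F5. I2/DMSO should close the apigenin pyranone of F5 to give flavone phenol F6, and NaH/MOMCl should convert F6 into 13.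

**Step 10.** The doubly ortho-substituted, donor-deactivated formyl group may react slowly, leaving time for the diazophosphonate to decompose or to attack elsewhere. The fallback sets out from 13 and comes back at 22, with the roles of dipole and dipolarophile exchanged so that no alkyne on ring A is needed. NH2OH·HCl/pyridine should convert 13 into oxime F7. PhI(OAc)2 in MeOH should dehydrogenate F7 to nitrile oxide F8, which its two ortho substituents protect from dimerization. Addition of F8 to 4-ethynylanisole should give the regioisomeric 3-aryl-5-(4-methoxyphenyl)isoxazole F9. Mo(CO)6 should open F9 to enaminone F10, with the amino group on C4''. Aqueous HCl in MeOH/THF then removes the acetal of F10, closes the phenol onto the C2'' carbonyl and hydrolyses the imine to give 22.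

**Step 2.** Iodination may partly go to C5, between the two benzyloxy groups, or go twice. The fallback sets out from 1 and comes back at 3. The symmetric aldehyde 1 is iodinated first (NIS, 1 equiv) to give 2,4,6-trihydroxy-3-iodobenzaldehyde F11; the two open positions are equivalent, so there is no regiochemical question. Dibenzylation of F11 (BnBr, K2CO3) should take the para hydroxyl and the less hindered ortho hydroxyl, leaving the hydroxyl between iodine and the formyl group chelated, which is 3.

**Step 16.** Debenzylation may stop short at the chelated C5 and C5'' ethers, or escaping benzyl cations may alkylate C6, C8 or C6''. The fallback sets out from 22 and comes back at 23: catalytic hydrogenolysis (H2, Pd/C, THF/MeOH), stopped before the C2=C3 bonds are reduced. It makes no new compound.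

## Further compounds

F1 | step 13 | 3-{4,6-bis(benzyloxy)-3-[2-(benzyloxy)-5-(5,7-bis(benzyloxy)-4-oxo-4H-chromen-2-yl)phenyl]-2-(methoxymethoxy)phenyl}-1-(4-methoxyphenyl)prop-2-yn-1-one | COCOc1c(C#CC(=O)c2ccc(OC)cc2)c(OCc2ccccc2)cc(OCc2ccccc2)c1-c1cc(-c2cc(=O)c3c(OCc4ccccc4)cc(OCc4ccccc4)cc3o2)ccc1OCc1ccccc1
F2 | step 13 | (E)-3-{4,6-bis(benzyloxy)-3-[2-(benzyloxy)-5-(5,7-bis(benzyloxy)-4-oxo-4H-chromen-2-yl)phenyl]-2-(methoxymethoxy)phenyl}-1-(4-methoxyphenyl)-3-(pyrrolidin-1-yl)prop-2-en-1-one | COCOc1c(/C(N2CCCC2)=C\C(=O)c2ccc(OC)cc2)c(OCc2ccccc2)cc(OCc2ccccc2)c1-c1cc(-c2cc(=O)c3c(OCc4ccccc4)cc(OCc4ccccc4)cc3o2)ccc1OCc1ccccc1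
F3 | step 9 | 4-(benzyloxy)-3-(4,4,5,5-tetramethyl-1,3,2-dioxaborolan-2-yl)benzaldehyde | O=Cc1ccc(OCc2ccccc2)c(B2OC(C)(C)C(C)(C)O2)c1
F4 | step 9 | 4,6-bis(benzyloxy)-3-[2-(benzyloxy)-5-formylphenyl]-2-hydroxybenzaldehyde | O=Cc1ccc(OCc2ccccc2)c(-c2c(O)c(C=O)c(OCc3ccccc3)cc2OCc2ccccc2)c1
F5 | step 9 | (E)-3-{4-(benzyloxy)-3-[4,6-bis(benzyloxy)-3-formyl-2-hydroxyphenyl]phenyl}-1-[2,4-bis(benzyloxy)-6-hydroxyphenyl]prop-2-en-1-one | O=Cc1c(O)c(-c2cc(/C=C/C(=O)c3c(O)cc(OCc4ccccc4)cc3OCc3ccccc3)ccc2OCc2ccccc2)c(OCc2ccccc2)cc1OCc1ccccc1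
F6 | step 9 | 4,6-bis(benzyloxy)-3-{2-(benzyloxy)-5-[5,7-bis(benzyloxy)-4-oxo-4H-chromen-2-yl]phenyl}-2-hydroxybenzaldehyde | O=Cc1c(O)c(-c2cc(-c3cc(=O)c4c(OCc5ccccc5)cc(OCc5ccccc5)cc4o3)ccc2OCc2ccccc2)c(OCc2ccccc2)cc1OCc1ccccc1
F7 | step 10 | (E)-oxime of aldehyde 13 | COCOc1c(/C=N/O)c(OCc2ccccc2)cc(OCc2ccccc2)c1-c1cc(-c2cc(=O)c3c(OCc4ccccc4)cc(OCc4ccccc4)cc3o2)ccc1OCc1ccccc1
F8 | step 10 | 4,6-bis(benzyloxy)-3-{2-(benzyloxy)-5-[5,7-bis(benzyloxy)-4-oxo-4H-chromen-2-yl]phenyl}-2-(methoxymethoxy)benzonitrile oxide | COCOc1c(C#[N+][O-])c(OCc2ccccc2)cc(OCc2ccccc2)c1-c1cc(-c2cc(=O)c3c(OCc4ccccc4)cc(OCc4ccccc4)cc3o2)ccc1OCc1ccccc1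
F9 | step 10 | 5,7-bis(benzyloxy)-2-{4-(benzyloxy)-3-[4,6-bis(benzyloxy)-2-(methoxymethoxy)-3-[5-(4-methoxyphenyl)isoxazol-3-yl]phenyl]phenyl}-4H-chromen-4-one | COCOc1c(-c2cc(-c3ccc(OC)cc3)on2)c(OCc2ccccc2)cc(OCc2ccccc2)c1-c1cc(-c2cc(=O)c3c(OCc4ccccc4)cc(OCc4ccccc4)cc3o2)ccc1OCc1ccccc1
F10 | step 10 | (Z)-3-amino-3-{4,6-bis(benzyloxy)-3-[2-(benzyloxy)-5-(5,7-bis(benzyloxy)-4-oxo-4H-chromen-2-yl)phenyl]-2-(methoxymethoxy)phenyl}-1-(4-methoxyphenyl)prop-2-en-1-one | COCOc1c(/C(N)=C/C(=O)c2ccc(OC)cc2)c(OCc2ccccc2)cc(OCc2ccccc2)c1-c1cc(-c2cc(=O)c3c(OCc4ccccc4)cc(OCc4ccccc4)cc3o2)ccc1OCc1ccccc1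
F11 | step 2 | 2,4,6-trihydroxy-3-iodobenzaldehyde | O=Cc1c(O)cc(O)c(I)c1O
F0 | step 16 | none | none
A1 | alternative 1 | 3-ethoxycyclobut-2-en-1-one | CCOC1=CC(=O)C1
A2 | alternative 1 | 2-[4-(benzyloxy)-3-{[tri(propan-2-yl)silyl]oxyethynyl}phenyl]-1,3-dioxolane | CC(C)[Si](OC#Cc1cc(C2OCCO2)ccc1OCc1ccccc1)(C(C)C)C(C)C
A3 | alternative 1 | 2-[2-(benzyloxy)-5-(1,3-dioxolan-2-yl)phenyl]-5-ethoxy-3-{[tri(propan-2-yl)silyl]oxy}phenol | CCOc1cc(O)c(-c2cc(C3OCCO3)ccc2OCc2ccccc2)c(O[Si](C(C)C)(C(C)C)C(C)C)c1
A4 | alternative 2 | 6-[(E)-4-{4-(benzyloxy)-3-[5,7-bis(benzyloxy)-2-(4-methoxyphenyl)-4-oxo-4H-chromen-8-yl]phenyl}-2-oxobut-3-enyl]-4-hydroxy-2H-pyran-2-one | O=C(Cc1cc(O)cc(=O)o1)/C=C/c1ccc(OCc2ccccc2)c(-c2c(OCc3ccccc3)cc(OCc3ccccc3)c3c(=O)cc(-c4ccc(OC)cc4)oc23)c1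
A5 | alternative 2 | (E)-3-{4-(benzyloxy)-3-[5,7-bis(benzyloxy)-2-(4-methoxyphenyl)-4-oxo-4H-chromen-8-yl]phenyl}-1-(2,4,6-trihydroxyphenyl)prop-2-en-1-one | O=C(/C=C/c1ccc(OCc2ccccc2)c(-c2c(OCc3ccccc3)cc(OCc3ccccc3)c3c(=O)cc(-c4ccc(OC)cc4)oc23)c1)c1c(O)cc(O)cc1O
A6 | alternative 3 | 5,7-bis(benzyloxy)-8-[(1Z,3E)-4-methoxy-2-(trimethylsilyloxy)buta-1,3-dienyl]-2-(4-methoxyphenyl)-4H-chromen-4-one | CO/C=C/C(O[Si](C)(C)C)=C/c1c(OCc2ccccc2)cc(OCc2ccccc2)c2c(=O)cc(-c3ccc(OC)cc3)oc12
A7 | alternative 3 | methyl propiolate | C#CC(=O)OC
A8 | alternative 3 | methyl 3-[5,7-bis(benzyloxy)-2-(4-methoxyphenyl)-4-oxo-4H-chromen-8-yl]-4-hydroxybenzoate | COC(=O)c1ccc(O)c(-c2c(OCc3ccccc3)cc(OCc3ccccc3)c3c(=O)cc(-c4ccc(OC)cc4)oc23)c1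
A9 | alternative 3 | (E)-1-[5,7-bis(benzyloxy)-2-(4-methoxyphenyl)-4-oxo-4H-chromen-8-yl]-4-methoxybut-3-en-2-one | CO/C=C/C(=O)Cc1c(OCc2ccccc2)cc(OCc2ccccc2)c2c(=O)cc(-c3ccc(OC)cc3)oc12
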